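**Retrosynthetic overview**

1. The two angelates go on last, onto a trans-1,3-diol; the ring ketone is released from a dimethyl ketal in the same pot as desilylation.
2. The seven-membered ring is formed second, at the bond between the gem-dimethyl carbon and the cyclobutane CH: a tertiary radical made by hydrogen-atom transfer to an isopropenyl carbinol side chain adds to a cyclobutanone tosylhydrazone, and loss of N2 leaves the cyclobutane C–H.
3. The cyclobutane and the six-membered ring are formed first and together, by an intramolecular [2+2] cycloaddition of a vinylketene with an E-trisubstituted alkene. It forms the bond between the bridgehead CH alpha to the ring ketone (the ketene alpha carbon) and the quaternary methyl-bearing cyclobutane carbon (the disubstituted alkene terminus), and also the bond between the other bridgehead and the carbonyl bridge.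
4. The feature that allows this: the cyclobutane CH that carries the gem-dimethyl carbon can be a ketene carbonyl carbon, and the ring ketone carbon, as its methyl enol ether, is the vinyl carbon of the vinylketene. The three ring atoms C(OMe)=CH–CH(Me) are the tether, and the quaternary methyl carbon takes the positive charge, which dictates the bridged (pinane-type) regiochemistry.
5. The acyclic acid 12 comes from an Evans alkylation (CH–Me centre), a Wittig reaction (E alkene) and a boron aldol / anti reduction pair (1,3-anti diol).

Key step: step 9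

**Route**

Step 1
Reactants: 1 (4S)-4-benzyl-3-propanoyl-1,3-oxazolidin-2-one; 2 methyl (2E)-4-bromo-3-methoxybut-2-enoate
Product: 3 methyl (2E,5R)-6-[(4S)-4-benzyl-2-oxo-1,3-oxazolidin-3-yl]-3-methoxy-5-methyl-6-oxohex-2-enoate
Conditions: NaN(SiMe3)2, THF, −78 °C; then 2, −78 to −30 °C
Reagents that add atoms: none
Why: Evans asymmetric alkylation, in which the chelated Z sodium enolate should be alkylated by the allylic bromide on the face opposite the benzyl group, setting the methyl-bearing centre as R (the beta-methoxy group suppresses conjugate addition).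

Step 2
Reactants: 3
Product: 4 methyl (2E,5R)-6-hydroxy-3-methoxy-5-methylhex-2-enoate
Conditions: NaBH4, THF/H2O, 0 to 23 °C
Reagents that add atoms: none
Why: Reductive cleavage of the N-acyl oxazolidinone by borohydride should be much faster than attack on the deactivated beta-methoxy enoate, so the primary alcohol is released with the stereocentre untouched and the auxiliary is recovered.

Step 3
Reactants: 4
Product: 5 methyl (2E,5R)-3-methoxy-5-methyl-6-oxohex-2-enoate
Conditions: Dess–Martin periodinane, pyridine, CH2Cl2, 0 to 23 °C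
Reagents that add atoms: none
Why: Dess–Martin oxidation under pyridine buffer should give the alpha-branched aldehyde without acid or base strong enough to epimerise it.

Step 4
Reactants: 5; 6 3-(triphenyl-λ5-phosphanylidene)butan-2-one
Product: 7 methyl (2E,5R,6E)-3-methoxy-5,7-dimethyl-8-oxonona-2,6-dienoate
Conditions: toluene, 90 °C
Reagents that add atoms: none
Why: Wittig olefination with a stabilised acyl ylide should give the trisubstituted enone with E geometry (chain trans, methyl cis to the CH–Me carbon), and the weakly basic ylide leaves the alpha stereocentre intact.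

Step 5
Reactants: 7; 8 methacrolein (2-methylprop-2-enal)
Product: 9 methyl (2E,5R,6E,10R)-10-hydroxy-3-methoxy-5,7,11-trimethyl-8-oxododeca-2,6,11-trienoate
Conditions: (−)-Ipc2BCl, Et3N, Et2O, −78 to 0 °C; then 8, −78 to −20 °C; then H2O2, pH 7 buffer, MeOH, 0 °C
Reagents that add atoms: none
Why: Paterson boron aldol reaction of a methyl ketone, in which the diisopinocampheyl enol borinate should add to the aldehyde Re face through a cyclic transition state, so the R carbinol is set by reagent control (the remote methyl centre has no influence).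

Step 6
Reactants: 9
Product: 10 methyl (2E,5R,6E,8R,10R)-8,10-dihydroxy-3-methoxy-5,7,11-trimethyldodeca-2,6,11-trienoate
Conditions: Me4NBH(OAc)3, MeCN/AcOH (1:1), −30 °C
Reagents that add atoms: none
Why: Evans–Saksena reduction, in which the free hydroxyl binds boron and delivers hydride intramolecularly through a chair transition state, should give the 1,3-anti diol (new carbinol R) with 1,2-reduction of the enone only.

Step 7
Reactants: 10
Product: 11 methyl (2E,5R,6E,8R,10R)-8,10-bis(tert-butyldimethylsilyloxy)-3-methoxy-5,7,11-trimethyldodeca-2,6,11-trienoate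
Conditions: TBSOTf, 2,6-lutidine, CH2Cl2, −78 to 0 °C
Reagents that add atoms: tert-butyldimethylsilyl triflate, CC(C)(C)[Si](C)(C)OS(=O)(=O)C(F)(F)F
Why: Standard silylation of both secondary allylic alcohols gives ethers that should survive acid chloride formation, hot amine, radical conditions and mild acid; no stereocentre changes.

Step 8
Reactants: 11
Product: 12 (2E,5R,6E,8R,10R)-8,10-bis(tert-butyldimethylsilyloxy)-3-methoxy-5,7,11-trimethyldodeca-2,6,11-trienoic acid
Conditions: LiOH·H2O, THF/MeOH/H2O, 45 °C; then aq. HCl to pH 4, 0 °C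
Reagents that add atoms: lithium hydroxide, [Li+].[OH-]
Why: Saponification of the vinylogous carbonate ester is slow but clean at 45 °C, and acidification only to pH 4 should leave the enol ether and the silyl ethers intact.

Step 9
Reactants: 12
Product: 15 2-methoxy-4,7-dimethyl-7-[(1R,3R)-1,3-bis(tert-butyldimethylsilyloxy)-4-methylpent-4-en-1-yl]bicyclo[3.1.1]hept-2-en-6-one (4-methyl on the side of the carbonyl bridge; 7-methyl syn and side chain anti to the enol ether bridge), via acid chloride 13 (not isolated), via vinylketene 14 (not isolated)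
Conditions: 1-chloro-N,N,2-trimethylprop-1-en-1-amine, CH2Cl2, 0 to 23 °C; then slow addition to Et3N, toluene, 110 °C (0.005 M)
Reagents that add atoms: none
Why: Acid chloride 13 loses HCl by 1,4-elimination to vinylketene 14, whose carbonyl carbon is attacked in the ketene plane by the CH terminus of the E-trisubstituted alkene while positive charge builds on the disubstituted terminus, and the ketene alpha carbon then closes onto that carbon in an asynchronous, stereospecific [2+2] cycloaddition. The closest known reaction type is the intramolecular vinylketene–alkene cycloaddition of 2,6-dienoyl chlorides that gives chrysanthenone-type bicyclo[3.1.1]hept-2-en-6-ones. The six-membered ring closes by the bond between the ketene carbonyl carbon and the alkene CH (exo with respect to the alkene, over the C(OMe)=CH–CH(Me) tether), and the four-membered ring closes by the bond between the ketene alpha carbon (the future ketone-alpha bridgehead) and the methyl-bearing alkene carbon (the future quaternary carbon). The quaternary centre follows from suprafacial addition to the E alkene (methyl syn to the enol ether bridge, oxygenated chain anti), the two bridgeheads are fixed by the bridging, and the absolute sense is set by the existing CH–Me centre, whose hydrogen should eclipse the alkene plane next to the cis methyl (A(1,3) strain) so that the ring methyl ends on the side of the carbonyl bridge. The step needs bridged rather than fused regiochemistry, which the alkene secures because its more substituted distal carbon takes the positive charge, and it needs the cyclising geometry of 14, which at 110 °C should be fed from the other isomer through reversible four-electron closure to the cyclobutenone; the isopropenyl group is out of reach.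

Step 10
Reactants: 15
Product: 17 N'-{2,2-dimethoxy-4,7-dimethyl-7-[(1R,3R)-1,3-bis(tert-butyldimethylsilyloxy)-4-methylpent-4-en-1-yl]bicyclo[3.1.1]heptan-6-ylidene}-4-methylbenzenesulfonohydrazide (ring configuration as in 15), via tosylhydrazone enol ether 16 (not isolated)
Conditions: TsNHNH2, 3 Å molecular sieves, MeOH, 40 °C; then PPTS (10 mol %), 23 °C
Reagents that add atoms: 4-methylbenzenesulfonohydrazide, Cc1ccc(cc1)S(=O)(=O)NN; methanol, CO
Why: Hydrazone condensation at the strained, non-enolisable cyclobutanone (the only ketone) followed by acid-catalysed Markovnikov addition of methanol to the enol ether should give the dimethyl ketal, which removes the one other alkene prone to hydrogen-atom transfer and any acceptor that could trigger cyclobutane opening; no stereocentre changes.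

Step 11
Reactants: 17
Product: 20 (1R,2R,3R,5R,7S,8S,9R)-3,5-bis(tert-butyldimethylsilyloxy)-11,11-dimethoxy-2,6,6,9-tetramethyltricyclo[5.4.0.0^2,8]undecane, via cyclised tosylhydrazide 18 (not isolated), via alkyl diazene 19 (not isolated)
Conditions: Fe(acac)3 (30 mol %), PhSiH3, THF/MeOH, 60 °C; then NaOAc, MeOH, 65 °C
Reagents that add atoms: none
Why: Hydrogen-atom transfer from an iron hydride to the isopropenyl group gives the tertiary radical (creating the second methyl of the gem-dimethyl group), which should add 7-exo to the hydrazone carbon from the only face the tether can reach (radical alkene–sulfonylhydrazone coupling), and base-induced loss of sulfinate from 18 gives diazene 19, which extrudes N2 to leave C–H (as in the Caglioti reduction); the new CH centre is fixed by the ring.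

Step 12
Reactants: 20
Product: 21 (1R,2R,3R,5R,7S,8S,9R)-3,5-dihydroxy-2,6,6,9-tetramethyltricyclo[5.4.0.0^2,8]undecan-11-one (numbered as in 24)
Conditions: 48% aq. HF, MeCN, 0 to 23 °C
Reagents that add atoms: water, O
Why: Aqueous HF should cleave both silyl ethers and hydrolyse the dimethyl ketal to the ketone in one operation, and none of the stereocentres is epimerisable under these conditions.

Step 13
Reactants: 21; 22 angelic acid [(2Z)-2-methylbut-2-enoic acid]
Product: 24 (1R,2R,3R,5R,7S,8S,9R)-2,6,6,9-tetramethyl-11-oxotricyclo[5.4.0.0^2,8]undecane-3,5-diyl bis[(2Z)-2-methylbut-2-enoate], via angelic 2,4,6-trichlorobenzoic anhydride 23 (not isolated)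
Conditions: 22 (3 equiv), 2,4,6-trichlorobenzoyl chloride (3 equiv), Et3N, toluene, 23 °C; then 21, toluene, 80 °C
Reagents that add atoms: angelic acid (second molecule of 22), C/C=C(/C)C(=O)O
Why: Yamaguchi-type esterification through mixed anhydride 23 without a nucleophilic catalyst should acylate both hindered secondary alcohols at the angeloyl carbonyl with the Z geometry kept, one molecule of angelic acid being taken up per hydroxyl (two in all), and no stereocentre is touched.

**Compound list**

1 | (4S)-4-benzyl-3-propanoyl-1,3-oxazolidin-2-one | CCC(=O)N1[C@@H](Cc2ccccc2)COC1=O | starting material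
2 | methyl (2E)-4-bromo-3-methoxybut-2-enoate | COC(=O)/C=C(/OC)CBr | starting material
3 | methyl (2E,5R)-6-[(4S)-4-benzyl-2-oxo-1,3-oxazolidin-3-yl]-3-methoxy-5-methyl-6-oxohex-2-enoate | COC(=O)/C=C(/OC)C[C@@H](C)C(=O)N1[C@@H](Cc2ccccc2)COC1=O | intermediate
4 | methyl (2E,5R)-6-hydroxy-3-methoxy-5-methylhex-2-enoate | COC(=O)/C=C(/OC)C[C@@H](C)CO | intermediate
5 | methyl (2E,5R)-3-methoxy-5-methyl-6-oxohex-2-enoate | COC(=O)/C=C(/OC)C[C@@H](C)C=O | intermediate
6 | 3-(triphenyl-λ5-phosphanylidene)butan-2-one | CC(=O)C(C)=P(c1ccccc1)(c1ccccc1)c1ccccc1 | starting material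
7 | methyl (2E,5R,6E)-3-methoxy-5,7-dimethyl-8-oxonona-2,6-dienoate | COC(=O)/C=C(/OC)C[C@@H](C)/C=C(\C)C(C)=O | intermediate
8 | methacrolein | CC(=C)C=O | starting material
9 | methyl (2E,5R,6E,10R)-10-hydroxy-3-methoxy-5,7,11-trimethyl-8-oxododeca-2,6,11-trienoate | COC(=O)/C=C(/OC)C[C@@H](C)/C=C(\C)C(=O)C[C@@H](O)C(C)=C | intermediate
10 | methyl (2E,5R,6E,8R,10R)-8,10-dihydroxy-3-methoxy-5,7,11-trimethyldodeca-2,6,11-trienoate | COC(=O)/C=C(/OC)C[C@@H](C)/C=C(\C)[C@H](O)C[C@@H](O)C(C)=C | intermediate
11 | methyl (2E,5R,6E,8R,10R)-8,10-bis(tert-butyldimethylsilyloxy)-3-methoxy-5,7,11-trimethyldodeca-2,6,11-trienoate | COC(=O)/C=C(/OC)C[C@@H](C)/C=C(\C)[C@H](O[Si](C)(C)C(C)(C)C)C[C@@H](O[Si](C)(C)C(C)(C)C)C(C)=C | intermediate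
12 | (2E,5R,6E,8R,10R)-8,10-bis(tert-butyldimethylsilyloxy)-3-methoxy-5,7,11-trimethyldodeca-2,6,11-trienoic acid | OC(=O)/C=C(/OC)C[C@@H](C)/C=C(\C)[C@H](O[Si](C)(C)C(C)(C)C)C[C@@H](O[Si](C)(C)C(C)(C)C)C(C)=C | intermediate
13 | acid chloride of 12 (not isolated) | ClC(=O)/C=C(/OC)C[C@@H](C)/C=C(\C)[C@H](O[Si](C)(C)C(C)(C)C)C[C@@H](O[Si](C)(C)C(C)(C)C)C(C)=C | intermediate
14 | vinylketene from 13 by loss of HCl, ketene CH and CH(Me) carbon cis on the enol ether double bond (not isolated) | O=C=C/C(OC)=C\[C@@H](C)/C=C(\C)[C@H](O[Si](C)(C)C(C)(C)C)C[C@@H](O[Si](C)(C)C(C)(C)C)C(C)=C | intermediate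
15 | 2-methoxy-4,7-dimethyl-7-[(1R,3R)-1,3-bis(tert-butyldimethylsilyloxy)-4-methylpent-4-en-1-yl]bicyclo[3.1.1]hept-2-en-6-one | C=C(C)[C@H](O[Si](C)(C)C(C)(C)C)C[C@@H](O[Si](C)(C)C(C)(C)C)[C@]2(C)[C@@H]3C(=O)[C@H]2C(OC)=C[C@H]3C | intermediate
16 | tosylhydrazone of 15 (not isolated) | C=C(C)[C@H](O[Si](C)(C)C(C)(C)C)C[C@@H](O[Si](C)(C)C(C)(C)C)[C@]2(C)[C@@H]3C(=NNS(=O)(=O)c4ccc(C)cc4)[C@H]2C(OC)=C[C@H]3C | intermediate
17 | tosylhydrazone dimethyl ketal (2,2-dimethoxy analogue of 16) | C=C(C)[C@H](O[Si](C)(C)C(C)(C)C)C[C@@H](O[Si](C)(C)C(C)(C)C)[C@]2(C)[C@@H]3C(=NNS(=O)(=O)c4ccc(C)cc4)[C@H]2C(OC)(OC)C[C@H]3C | intermediate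
18 | N'-[3,5-bis(tert-butyldimethylsilyloxy)-11,11-dimethoxy-2,6,6,9-tetramethyltricyclo[5.4.0.0^2,8]undecan-7-yl]-4-methylbenzenesulfonohydrazide, configuration as in 20 (not isolated) | CC(C)(C)[Si](C)(C)O[C@@H]1C[C@@H](O[Si](C)(C)C(C)(C)C)[C@]2(C)[C@@H]3[C@@](NNS(=O)(=O)c4ccc(C)cc4)([C@H]2C(OC)(OC)C[C@H]3C)C1(C)C | intermediate
19 | diazene from 18 by loss of toluenesulfinate (not isolated) | CC(C)(C)[Si](C)(C)O[C@@H]1C[C@@H](O[Si](C)(C)C(C)(C)C)[C@]2(C)[C@@H]3[C@@](N=N)([C@H]2C(OC)(OC)C[C@H]3C)C1(C)C | intermediate
20 | (1R,2R,3R,5R,7S,8S,9R)-3,5-bis(tert-butyldimethylsilyloxy)-11,11-dimethoxy-2,6,6,9-tetramethyltricyclo[5.4.0.0^2,8]undecane | CC(C)(C)[Si](C)(C)O[C@@H]1C[C@@H](O[Si](C)(C)C(C)(C)C)[C@]2(C)[C@@H]3[C@@H]([C@H]2C(OC)(OC)C[C@H]3C)C1(C)C | intermediate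
21 | (1R,2R,3R,5R,7S,8S,9R)-3,5-dihydroxy-2,6,6,9-tetramethyltricyclo[5.4.0.0^2,8]undecan-11-one (numbered as in 24) | O[C@@H]1C[C@@H](O)[C@]2(C)[C@@H]3[C@@H]([C@H]2C(=O)C[C@H]3C)C1(C)C | intermediate
22 | angelic acid, (2Z)-2-methylbut-2-enoic acid | C/C=C(/C)C(=O)O | starting material
23 | angelic 2,4,6-trichlorobenzoic anhydride (not isolated) | C/C=C(/C)C(=O)OC(=O)c1c(Cl)cc(Cl)cc1Cl | intermediate
24 | (1R,2R,3R,5R,7S,8S,9R)-2,6,6,9-tetramethyl-11-oxotricyclo[5.4.0.0^2,8]undecane-3,5-diyl bis[(2Z)-2-methylbut-2-enoate] | C/C=C(/C)C(=O)O[C@@H]1C[C@@H](OC(=O)/C(C)=C\C)[C@]2(C)[C@@H]3[C@@H]([C@H]2C(=O)C[C@H]3C)C1(C)C | target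

**Step count**

Total steps: 13. Longest linear sequence: 13 steps (from 1).

**Steps most likely to fail**

Step 11. The seven-membered radical closure onto the congested hydrazone carbon may be slower than quenching of the tertiary radical by the iron hydride, so that the isopropenyl group is only hydrogenated. The hydrazinyl radical formed after closure may also open the cyclobutane before it is reduced. The fallback sets out from 17 and comes back at 20, and replaces hydrogen-atom transfer by a sulfanyl-radical addition–cyclisation. PhSH and AIBN in benzene at 80 °C add reversibly to the isopropenyl terminus, so the tertiary radical is regenerated until it closes, and the thiol quenches the nitrogen radical quickly. This should give the cyclised phenylthiomethyl tosylhydrazide F1, as a mixture at the new quaternary carbon that does not matter later. NaOAc in MeOH at 65 °C then removes sulfinate and N2 to give the phenylthiomethyl analogue of 20 F2. Raney Ni in EtOH cleaves the C–S bond, which turns CH2SPh into the second methyl group and gives 20.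

Step 9. The 1,4-dehydrochlorination of the beta-methoxy enoyl chloride may be inefficient, and the ketene may oligomerise before it finds the alkene. The fallback sets out from 12 and comes back at 15, and uses a keteniminium ion in place of the ketene. Acid chloride 13 is treated with pyrrolidine and Et3N to give the pyrrolidine amide F3. Tf2O and 2,4,6-collidine in 1,2-dichloroethane at 80 °C should give, by O-triflation and gamma-deprotonation, a vinylketeniminium ion that is more electrophilic and cannot dimerise. It should add to the alkene with the same regio- and stereochemical course to give the cyclobutaniminium triflate F4, and aqueous NaHCO3 hydrolyses F4 to 15.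

Step 13. The angeloyl group may isomerise from Z to E during prolonged heating, and the two neopentylic alcohols may be acylated incompletely. The fallback sets out from 20 and comes back at 24, and acylates the alkoxides at low temperature while the ketone is still masked. Bu4NF in THF removes both silyl ethers to give the diol dimethyl ketal F5. Angelic anhydride F6 (from 22 and dicyclohexylcarbodiimide) with LiN(SiMe3)2 in THF at −78 to 0 °C should acylate both lithium alkoxides to the bis-angelate dimethyl ketal F7. PPTS in wet acetone then releases the ketone and gives 24.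

**Further compounds**

F1 | step 11 | N'-tosylhydrazide 18 with one methyl of the gem-dimethyl group replaced by phenylthiomethyl (mixture at that carbon) | CC(C)(C)[Si](C)(C)O[C@@H]1C[C@@H](O[Si](C)(C)C(C)(C)C)[C@]2(C)[C@@H]3[C@@](NNS(=O)(=O)c4ccc(C)cc4)([C@H]2C(OC)(OC)C[C@H]3C)C1(C)CSc5ccccc5
F2 | step 11 | phenylthiomethyl analogue of 20 (mixture at that carbon) | CC(C)(C)[Si](C)(C)O[C@@H]1C[C@@H](O[Si](C)(C)C(C)(C)C)[C@]2(C)[C@@H]3[C@@H]([C@H]2C(OC)(OC)C[C@H]3C)C1(C)CSc5ccccc5
F3 | step 9 | pyrrolidine amide of 12 | O=C(N1CCCC1)/C=C(/OC)C[C@@H](C)/C=C(\C)[C@H](O[Si](C)(C)C(C)(C)C)C[C@@H](O[Si](C)(C)C(C)(C)C)C(C)=C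
F4 | step 9 | pyrrolidinium-ylidene (cyclobutaniminium) triflate corresponding to ketone 15 | C=C(C)[C@H](O[Si](C)(C)C(C)(C)C)C[C@@H](O[Si](C)(C)C(C)(C)C)[C@]2(C)[C@@H]3C(=[N+]4CCCC4)[C@H]2C(OC)=C[C@H]3C.[O-]S(=O)(=O)C(F)(F)F
F5 | step 13 | diol dimethyl ketal (20 without silyl groups) | O[C@@H]1C[C@@H](O)[C@]2(C)[C@@H]3[C@@H]([C@H]2C(OC)(OC)C[C@H]3C)C1(C)C
F6 | step 13 | angelic anhydride | C/C=C(/C)C(=O)OC(=O)/C(C)=C\C
F7 | step 13 | bis-angelate dimethyl ketal (dimethyl ketal of 24) | C/C=C(/C)C(=O)O[C@@H]1C[C@@H](OC(=O)/C(C)=C\C)[C@]2(C)[C@@H]3[C@@H]([C@H]2C(OC)(OC)C[C@H]3C)C1(C)C
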